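## The problem

Compound 19 is a 3,3a-dihydro-1-benzofuran-6(2H)-one. Ring A, a cross-conjugated cyclohexadienone with a methoxy group on C5, and ring B, a dihydrofuran, share the C3a–C7a bond, and O1 ties C7a=C7–C6=O into a vinylogous ester. Three contiguous stereocentres line ring B: the quaternary C3a (allyl), C3 (methyl) and the benzylic C2 (3,4,5-trimethoxyphenyl), with methyl trans to allyl and cis to aryl, (2R,3S,3aS). C3a can only be made by C–C bond formation and cannot be corrected afterwards, but once in place it is the one element that distinguishes the two faces of ring B; C3 can then steer C2. C2 is the fragile centre: it is a benzylic carbon bound to a vinylogous carboxylate oxygen and an electron-rich arene, and the 2,3-cis arrangement is the less stable one. Ionisation in acid would cause epimerisation, reductive ring cleavage or carbon-bridged isomers, so C2 must be set late and under kinetic control. The 4-allyl dienone rules out heat (Cope shift of the allyl group) and strong acid (allyl migration), the terminal alkene rules out hydrogenation, and the C5 enol ether and the vinylogous ester rule out hard nucleophiles and long contact with aqueous acid. The enabling feature is that the C3 methyl and the C2 aryl both lie on the face of ring B opposite the allyl group. Hydrogenating a C2=C3 alkene that already bears the methyl would put the methyl on the allyl side, whereas a CH2 bridge laid across a C2=C3 enol ether from the open face and then severed at C2 leaves exactly the required pattern.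

## Retrosynthesis

**19 ⇒ 17.** The methyl carbon is reconnected to C2, giving cyclopropane 17; in the forward sense the C2–CH2 bond is cut by a proton and C2 receives hydride. The neighbouring options fail: C3 has no handle for alkylation or conjugate addition, and hydrogenation of a 3-methyl enol ether would deliver hydrogen, not carbon, from the open face. In 17 the configurations at C2 and C3 are a single question of one syn addition. The forward step must break C2–CH2 and not C2–C3 (which would expand the ring), deliver hydride anti to the new methyl, and keep acid exposure short.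

**17 ⇒ 15 + 16 (key disconnection).** Cutting C3–CH2 and C2–CH2 removes a methylene unit and leaves the planar enol ether 15 with C3a as its only stereocentre. An electrophilic zinc carbenoid from diiodomethane 16 is preferred to a metal carbene from diazomethane (which favours terminal and electron-poor alkenes) and to a sulfur ylide (which would attack the dienone). The forward reaction must choose the C2=C3 enol ether over three other alkenes and the face anti to allyl.

**15 ⇒ 14.** Cutting O1–C2 opens ring B to the alkynyl vinylogous acid 14. The alternative cut at O1–C7a would need a preformed C2 oxygen and a second stereocentre; the alkyne needs none and places the aryl group on a linear, easily made unit. The forward step is a 5-endo-dig addition of the C7a enol oxygen to the alkyne at room temperature.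

**14 ⇒ 13 ⇒ 12.** The enol of 14 is masked as the methyl vinylogous ester 13, and the C6 carbonyl of 13 is traced back to the doubly allylic CH2 of the 1,4-diene 12. This is the pattern a Birch reduction leaves, with one methoxy group (C5) kept and the other (on C7a) becoming the ring oxygen. The forward steps are a regioselective allylic oxidation and a hydrolysis that distinguishes a β-methoxy from an α-methoxy enone.

**12 ⇒ 10 + 11.** The C(sp)–C(aryl) bond is cut: Sonogashira coupling of alkyne 10 with 5-iodo-1,2,3-trimethoxybenzene 11 brings in the whole aryl group in one convergent step and keeps the electron-rich arene out of the reductive early steps.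

**10 ⇒ 9 ⇒ 8 ⇒ 7.** The alkyne carbon on C3a (the future C3) is the carbonyl carbon of amide 7; the terminal carbon comes from a one-carbon homologation of aldehyde 9, reached through alcohol 8. This uses the carboxyl carbon that directed the dearomatisation instead of discarding it.

**7 ⇒ 4 + 5, 4 ⇒ 1 + 2.** The C3a–allyl bond is cut: Birch reduction–alkylation of the chiral benzamide 4 with allyl bromide 5, via enolate 6, builds the quaternary centre and dearomatises ring A with both methoxy groups already in place. Amide 4 comes from 2,5-dimethoxybenzoic acid 1 and (R)-2-(methoxymethyl)pyrrolidine 2 through acid chloride 3. Every later stereocentre descends from this one event.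

## Roads not taken

**Alternative 1:** Cut C3a–C7a in ring A. Thermolysis of the squarate-derived cyclobutenone A2 would open it to a dienylketene, whose ketene carbon closes onto the alkene terminus by 6π electrocyclisation to give dienone A1.
- Merits: ring A arrives with its full oxygen pattern in one step; C2 and C3 are made beforehand by reliable acyclic chemistry; the route is convergent and uses no step beyond known reaction types. In this last respect it is better than the chosen plan.
- Weak points: the closing terminus is fully substituted, so the configuration of C3a depends on the geometry of a trisubstituted alkene and on a helical sense of closure that only the neighbouring C3 centre can bias. The temperature needed endangers the allyl group of A1 through [3,3] shifts. Closing ring B from A1 requires an acid-catalysed exchange at the vinylogous ester with a free benzylic C2 alcohol, the same ionisation risk the chosen plan faces.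
- Comparison: the chosen plan sets against it a C3a centre fixed by an auxiliary and a fully room-temperature sequence after dearomatisation.

**Alternative 2:** Cut O1–C7a. The C2 hydroxyl of the symmetric dienone A4 would add 5-exo-trig to one of the two diastereotopic enone β-carbons, giving the cis-fused adduct A3 and fixing C3a.
- Merits: A4 is short to reach by dearomatisation of a 2,6-dimethoxyphenol; the ring fusion is automatically cis; C2 and C3 are again made in the open chain. The road to A3 is shorter and better precedented than the road to 17.
- Weak points: the choice between the two enone arms rests on a small difference (methyl syn or anti to allyl), and the addition is reversible, so the outcome drifts towards thermodynamic control, which does not favour the 2,3-cis target. A3 has an extra methoxy group α to the carbonyl and lacks the C7=C7a double bond. No simple β-elimination removes it, so reductive cleavage and re-oxidation must follow while a retro-oxa-Michael reaction threatens C3a.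
- Comparison: the chosen plan has a single auxiliary-controlled stereo-determining step and a two-step endgame, but it carries the one unprecedented step that this alternative avoids.

**Alternative 3:** Cut C5–C6. An N-heterocyclic carbene would turn the aliphatic aldehyde of dialdehyde A6 into an acyl anion equivalent that adds to the vinylogous formyl carbon, closing ring A as acyloin A5.
- Merits: ring A is closed under neutral catalysis with ring B and all three stereocentres already present; no late acid is needed, which is a real advantage over the chosen plan.
- Weak points: in A6, C3a carries an allyl and a 2-oxoethyl arm, so its configuration requires telling apart two nearly identical three-carbon arms. The vinylogous formyl group is a deactivated electrophile and can itself form a carbene adduct. A5 still needs oxidation to the diosphenol and a regioselective O-methylation.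
- Comparison: the route is clearly longer; the chosen plan offers a short linear sequence and a C3a centre of secure origin.

Key step: step 10

Assumption: the (R)-2-(methoxymethyl)pyrrolidine amide is taken to direct allyl bromide to the enolate face that gives the (S)-configured quaternary carbon of 7, the sense expected for ortho-methoxybenzamides of this auxiliary; if the sense were reversed, the auxiliary from L-proline would be used and nothing else changes.

## Route

Step 1
Reactants: 1 2,5-dimethoxybenzoic acid; 2 (R)-2-(methoxymethyl)pyrrolidine
Product: 4 [(2R)-2-(methoxymethyl)pyrrolidin-1-yl](2,5-dimethoxyphenyl)methanone, via 2,5-dimethoxybenzoyl chloride 3 (not isolated)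
Conditions: (COCl)2, DMF (cat.), CH2Cl2, 0 °C → rt; evaporate; then 2, Et3N, CH2Cl2, 0 °C → rt
Reagents that add atoms: none
Why: Acid chloride formation followed by amidation of a secondary amine is routine acyl substitution; the auxiliary stereocentre is not involved.

Step 2
Reactants: 4 [(2R)-2-(methoxymethyl)pyrrolidin-1-yl](2,5-dimethoxyphenyl)methanone; 5 allyl bromide
Product: 7 [(1S)-1-allyl-2,5-dimethoxycyclohexa-2,5-dien-1-yl][(2R)-2-(methoxymethyl)pyrrolidin-1-yl]methanone, via potassium amide enolate 6 (not isolated)
Conditions: K (2.2 equiv), t-BuOH (1 equiv), NH3/THF, −78 °C; then 5, −78 °C; NH4Cl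
Reagents that add atoms: none
Why: Birch reduction–alkylation of a chiral benzamide: two electrons and one proton (at C4, para to the carboxamide) give the amide enolate, which is allylated at C1 while both methoxy groups stay on vinylic carbons; the quaternary centre is set by the pyrrolidine auxiliary in the chelated potassium enolate, in the facial sense assumed above.

Step 3
Reactants: 7 [(1S)-1-allyl-2,5-dimethoxycyclohexa-2,5-dien-1-yl][(2R)-2-(methoxymethyl)pyrrolidin-1-yl]methanone
Product: 8 [(1R)-1-allyl-2,5-dimethoxycyclohexa-2,5-dien-1-yl]methanol
Conditions: LiNH2BH3 (from BH3·NH3 and LiN(i-Pr)2), THF, 0 °C → rt; aq. NaOH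
Reagents that add atoms: none
Why: Lithium amidotrihydroborate reduces tertiary amides, hindered ones included, to primary alcohols with C–N cleavage and leaves enol ethers and isolated alkenes alone; the quaternary centre cannot epimerise (the descriptor changes only through priorities) and the auxiliary is recovered.

Step 4
Reactants: 8 [(1R)-1-allyl-2,5-dimethoxycyclohexa-2,5-dien-1-yl]methanol
Product: 9 (1S)-1-allyl-2,5-dimethoxycyclohexa-2,5-diene-1-carbaldehyde
Conditions: Dess–Martin periodinane, NaHCO3, CH2Cl2, 0 °C → rt
Reagents that add atoms: none
Why: Dess–Martin oxidation buffered with bicarbonate converts the neopentyl alcohol to the aldehyde without the acid that would hydrolyse the enol ethers; the aldehyde has no α-hydrogen and is used at once.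

Step 5
Reactants: 9 (1S)-1-allyl-2,5-dimethoxycyclohexa-2,5-diene-1-carbaldehyde
Product: 10 (6R)-6-allyl-6-ethynyl-1,4-dimethoxycyclohexa-1,4-diene
Conditions: dimethyl (1-diazo-2-oxopropyl)phosphonate, K2CO3, MeOH, 0 °C → rt
Reagents that add atoms: dimethyl (1-diazo-2-oxopropyl)phosphonate, COP(=O)(OC)C(=[N+]=[N-])C(C)=O
Why: Seyferth–Gilbert homologation with the Ohira–Bestmann reagent converts non-enolisable, α-quaternary aldehydes into terminal alkynes under mild carbonate conditions that the enol ethers tolerate.

Step 6
Reactants: 10 (6R)-6-allyl-6-ethynyl-1,4-dimethoxycyclohexa-1,4-diene; 11 5-iodo-1,2,3-trimethoxybenzene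
Product: 12 5-{[(1R)-1-allyl-2,5-dimethoxycyclohexa-2,5-dien-1-yl]ethynyl}-1,2,3-trimethoxybenzene
Conditions: PdCl2(PPh3)2 (3 mol%), CuI (6 mol%), Et3N, THF, rt
Reagents that add atoms: none
Why: Sonogashira coupling of a terminal alkyne with an aryl iodide proceeds at room temperature under basic conditions; no stereocentre or enol ether is affected.

Step 7
Reactants: 12 5-{[(1R)-1-allyl-2,5-dimethoxycyclohexa-2,5-dien-1-yl]ethynyl}-1,2,3-trimethoxybenzene
Product: 13 (4R)-4-allyl-2,5-dimethoxy-4-[(3,4,5-trimethoxyphenyl)ethynyl]cyclohexa-2,5-dien-1-one
Conditions: (C5H5NH)2Cr2O7, t-BuOOH, Celite, benzene, rt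
Reagents that add atoms: tert-butyl hydroperoxide, CC(C)(C)OO
Why: Kharasch-type allylic oxidation: the doubly allylic ring CH2 has by far the weakest C–H bond, and peroxyl trapping there followed by collapse of the mixed peroxide gives the cross-conjugated dienone, a conversion established for 1,4-dienes from Birch alkylation; hexavalent chromium acts as mediator and t-BuOOH as terminal oxidant.

Step 8
Reactants: 13 (4R)-4-allyl-2,5-dimethoxy-4-[(3,4,5-trimethoxyphenyl)ethynyl]cyclohexa-2,5-dien-1-one
Product: 14 (4R)-4-allyl-5-hydroxy-2-methoxy-4-[(3,4,5-trimethoxyphenyl)ethynyl]cyclohexa-2,5-dien-1-one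
Conditions: LiOH, THF/H2O, 0 °C → rt; then 1 M HCl to pH 4, 0 °C
Reagents that add atoms: water, O
Why: Vinylogous ester saponification: hydroxide adds to the β-methoxy enone carbon and expels methoxide, whereas the α-methoxy enone has no such addition–elimination path; the vinylogous carboxylate formed resists further attack.

Step 9
Reactants: 14 (4R)-4-allyl-5-hydroxy-2-methoxy-4-[(3,4,5-trimethoxyphenyl)ethynyl]cyclohexa-2,5-dien-1-one
Product: 15 (3aS)-3a-allyl-5-methoxy-2-(3,4,5-trimethoxyphenyl)-1-benzofuran-6(3aH)-one
Conditions: AuCl(PPh3) (5 mol%), AgOTf (5 mol%), CH2Cl2, rt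
Reagents that add atoms: none
Why: Gold-catalysed 5-endo-dig hydroalkoxylation (cycloisomerisation), the reaction type that turns ortho-alkynylphenols into 2-arylbenzofurans: the enol oxygen next to the quaternary carbon adds to the π-activated alkyne at the aryl-bearing carbon and protodeauration gives the enol ether; room temperature avoids the Cope shift of the allyl group.

Step 10
Reactants: 15 (3aS)-3a-allyl-5-methoxy-2-(3,4,5-trimethoxyphenyl)-1-benzofuran-6(3aH)-one; 16 diiodomethane
Product: 17 (1aS,6aR,6bS)-6a-allyl-5-methoxy-1a-(3,4,5-trimethoxyphenyl)-1,1a,6a,6b-tetrahydro-4H-cyclopropa[b][1]benzofuran-4-one (the 2,3-methano adduct of 15, CH2 anti to allyl)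
Conditions: Et2Zn (2 equiv), CF3CO2H (2 equiv), 16 (2 equiv), CH2Cl2, 0 °C; then 15, 0 °C → rt
Reagents that add atoms: none
Why: Simmons–Smith cyclopropanation with the acyloxy zinc carbenoid CF3CO2ZnCH2I; the closest known reaction type is methylene transfer to enol ethers, enol esters and styrenes. The electrophilic carbenoid transfers CH2 to C2=C3 in a concerted, stereospecific syn addition through a butterfly-type transition state, forming C3–CH2 and C2–CH2 together. The three-membered ring closes by this [2+1] addition, iodide leaving the carbenoid carbon as the second C–C bond forms, so ring B becomes a cis-fused 2-oxabicyclo[3.1.0]hexane. Both new stereocentres, C2 and C3, are fixed by the face of approach, which the quaternary C3a controls: the allyl group stands over one face of the flat ring B, while the other face meets only the sp2 C4–H of ring A. Chemoselectivity rests on nucleophilicity: C2=C3 is an aryl-conjugated enol ether, whereas the allyl alkene is monosubstituted and unactivated and the two alkenes of ring A are conjugated to the carbonyl group. A small excess of reagent at 0 °C with monitoring should keep the allyl group untouched.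

Step 11
Reactants: 17 (1aS,6aR,6bS)-6a-allyl-5-methoxy-1a-(3,4,5-trimethoxyphenyl)-1,1a,6a,6b-tetrahydro-4H-cyclopropa[b][1]benzofuran-4-one
Product: 19 (2R,3S,3aS)-3a-allyl-5-methoxy-3-methyl-2-(3,4,5-trimethoxyphenyl)-3,3a-dihydro-1-benzofuran-6(2H)-one, via C2 oxocarbenium trifluoroacetate 18 (not isolated)
Conditions: CF3CO2H (5 equiv), Et3SiH (5 equiv), CH2Cl2, −40 → 0 °C
Reagents that add atoms: none
Why: Proposed new method: protonation of the cyclopropane at its CH2 carbon, the least substituted one, cleaves the C2–CH2 bond because the charge then rests on C2, stabilised by O1 and the trimethoxyphenyl ring, so the methylene stays on C3 as methyl with the configuration set in step 10; Et3SiH, present from the start, delivers hydride to the planar ion 18 on the face opposite the adjacent C3 methyl, giving aryl cis to methyl under kinetic control; the closest known reaction types are acid opening of alkoxycyclopropanes to α-methyl carbonyl compounds, ionic hydrogenation of arylcyclopropanes and silane reduction of 2-aryl oxocarbenium ions anti to a C3 substituent, but their combination on a cyclopropane fused to a vinylogous ester has not been shown.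

## Compound list

1 | 2,5-dimethoxybenzoic acid | COc1ccc(OC)c(C(=O)O)c1 | starting material
2 | (R)-2-(methoxymethyl)pyrrolidine | COC[C@H]1CCCN1 | starting material
3 | 2,5-dimethoxybenzoyl chloride | COc1ccc(OC)c(C(=O)Cl)c1 | intermediate (not isolated)
4 | [(2R)-2-(methoxymethyl)pyrrolidin-1-yl](2,5-dimethoxyphenyl)methanone | COc1ccc(OC)c(C(=O)N2CCC[C@@H]2COC)c1 | intermediate
5 | allyl bromide | C=CCBr | starting material
6 | potassium (2,5-dimethoxycyclohexa-2,5-dien-1-ylidene)[(2R)-2-(methoxymethyl)pyrrolidin-1-yl]methanolate | [K+].[O-]C(N1CCC[C@@H]1COC)=C1C=C(OC)CC=C1OC | intermediate (not isolated)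
7 | [(1S)-1-allyl-2,5-dimethoxycyclohexa-2,5-dien-1-yl][(2R)-2-(methoxymethyl)pyrrolidin-1-yl]methanone | C=CC[C@@]1(C(=O)N2CCC[C@@H]2COC)C(OC)=CCC(OC)=C1 | intermediate
8 | [(1R)-1-allyl-2,5-dimethoxycyclohexa-2,5-dien-1-yl]methanol | C=CC[C@@]1(CO)C(OC)=CCC(OC)=C1 | intermediate
9 | (1S)-1-allyl-2,5-dimethoxycyclohexa-2,5-diene-1-carbaldehyde | C=CC[C@@]1(C=O)C(OC)=CCC(OC)=C1 | intermediate
10 | (6R)-6-allyl-6-ethynyl-1,4-dimethoxycyclohexa-1,4-diene | C=CC[C@@]1(C#C)C(OC)=CCC(OC)=C1 | intermediate
11 | 5-iodo-1,2,3-trimethoxybenzene | COc1cc(I)cc(OC)c1OC | starting material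
12 | 5-{[(1R)-1-allyl-2,5-dimethoxycyclohexa-2,5-dien-1-yl]ethynyl}-1,2,3-trimethoxybenzene | C=CC[C@@]1(C#Cc2cc(OC)c(OC)c(OC)c2)C(OC)=CCC(OC)=C1 | intermediate
13 | (4R)-4-allyl-2,5-dimethoxy-4-[(3,4,5-trimethoxyphenyl)ethynyl]cyclohexa-2,5-dien-1-one | C=CC[C@@]1(C#Cc2cc(OC)c(OC)c(OC)c2)C(OC)=CC(=O)C(OC)=C1 | intermediate
14 | (4R)-4-allyl-5-hydroxy-2-methoxy-4-[(3,4,5-trimethoxyphenyl)ethynyl]cyclohexa-2,5-dien-1-one | C=CC[C@@]1(C#Cc2cc(OC)c(OC)c(OC)c2)C(O)=CC(=O)C(OC)=C1 | intermediate
15 | (3aS)-3a-allyl-5-methoxy-2-(3,4,5-trimethoxyphenyl)-1-benzofuran-6(3aH)-one | C=CC[C@]12C=C(OC)C(=O)C=C1OC(c1cc(OC)c(OC)c(OC)c1)=C2 | intermediate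
16 | diiodomethane | ICI | starting material
17 | (1aS,6aR,6bS)-6a-allyl-5-methoxy-1a-(3,4,5-trimethoxyphenyl)-1,1a,6a,6b-tetrahydro-4H-cyclopropa[b][1]benzofuran-4-one | C=CC[C@]12C=C(OC)C(=O)C=C1O[C@@]3(c4cc(OC)c(OC)c(OC)c4)C[C@@H]23 | intermediate
18 | 2-aryl oxocarbenium ion (O1=C2 cation of the ring-opened cyclopropane, C3 methyl anti to allyl) as trifluoroacetate | C=CC[C@]12C=C(OC)C(=O)C=C1[O+]=C(c1cc(OC)c(OC)c(OC)c1)[C@H]2C.[O-]C(=O)C(F)(F)F | intermediate (not isolated)
19 | (2R,3S,3aS)-3a-allyl-5-methoxy-3-methyl-2-(3,4,5-trimethoxyphenyl)-3,3a-dihydro-1-benzofuran-6(2H)-one | C=CC[C@]12C=C(OC)C(=O)C=C1O[C@@H](c1cc(OC)c(OC)c(OC)c1)[C@H]2C | target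

## Step count and least certain steps

Total: 11 steps. Longest linear sequence: 11 steps (1 → 19); compounds 2, 5, 11 and 16 are purchased.

**Step 11 (proposed new method).** The cyclopropane may need an acidity and time at which the benzylic C2–O1 bond of the product ionises, leading to reductive opening of ring B by the silane, epimerisation at C2 or allyl migration in the protonated dienone. Hydride delivery may also be incompletely face-selective. The fallback uses known chemistry, sets out from 17 and returns at 19. Dilute HCl in aqueous THF (rt to 40 °C) hydrolyses the vinylogous ester link and opens the resulting arylcyclopropanol at its CH2 carbon, giving the α-methyl aryl ketone F1 with C3 unchanged. NaBH4 in MeOH at −20 °C, acting on the sodium salt of the vinylogous acid, reduces only the aryl ketone; Felkin–Anh approach anti to the quaternary substituent should favour the anti alcohol F2. Mitsunobu closure (PPh3, DIAD, THF, 0 °C), in which the vinylogous acid oxygen displaces the activated benzylic hydroxyl with inversion, then gives 19 without strong acid.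

**Step 10 (key step).** Methylene transfer may be unselective between the enol ether and the allyl alkene, or sluggish because O1 is a weakened donor and C3 is neopentyl; the facial preference anti to allyl may also be incomplete. The fallback sets out from 15 and returns at 17. Dibromocarbene (CHBr3, KOt-Bu, pentane/THF, −30 °C), a small free carbene that discriminates more sharply in favour of donor-substituted alkenes, gives the dibromocyclopropane F3. Bu3SnH (2.2 equiv) with Et3B/air in benzene at rt to 60 °C then removes both bromine atoms and gives 17.

**Step 9.** The gold-activated alkyne may be intercepted by the allyl alkene (cycloisomerisation of the 1,5-enyne) instead of the enol oxygen. The fallback sets out from 14 and returns at 15. Iodocyclisation (I2, NaHCO3, MeCN, 0 °C) closes ring B through an iodonium ion, with no carbene-type pathway open to the enyne, and gives the 3-iodo enol ether F4. Hydrodeiodination (Bu3SnH, Pd(PPh3)4 cat., THF, rt) gives 15.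

**Step 7.** Oxidation may stray to the allyl CH2 or the electron-rich aryl alkyne, the peroxyl radical may be trapped at a methoxy-bearing terminus of the pentadienyl radical, or acidic chromium species may hydrolyse an enol ether. The fallback sets out from 10 and returns at 13. The same oxidation is run on the simpler alkyne 10, before the arene is present, to give the ethynyl dienone F5. Sonogashira coupling of F5 with 11 (PdCl2(PPh3)2, CuI, Et3N, THF, rt) gives 13.

**Step 2.** Allyl bromide may approach the enolate from the face opposite to the one assumed, or with selectivity eroded by the 5-methoxy group. The fallback sets out from 3 and returns at 8. (S)-2-(Methoxymethyl)pyrrolidine is used to form the enantiomeric-auxiliary amide F6. Birch reduction–allylation under the step 2 conditions gives the diastereomeric amide F7, with the (S)-configured quaternary carbon. LiNH2BH3 reduction as in step 3 gives 8; where only selectivity is eroded, the diastereomers are separated while the auxiliary is still attached.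

## Further compounds

F1 | step 11 | (4R)-4-allyl-5-hydroxy-2-methoxy-4-[(2S)-1-oxo-1-(3,4,5-trimethoxyphenyl)propan-2-yl]cyclohexa-2,5-dien-1-one | C=CC[C@@]1([C@H](C)C(=O)c2cc(OC)c(OC)c(OC)c2)C(O)=CC(=O)C(OC)=C1
F2 | step 11 | (4S)-4-allyl-5-hydroxy-4-[(1S,2S)-1-hydroxy-1-(3,4,5-trimethoxyphenyl)propan-2-yl]-2-methoxycyclohexa-2,5-dien-1-one | C=CC[C@@]1([C@H](C)[C@H](O)c2cc(OC)c(OC)c(OC)c2)C(O)=CC(=O)C(OC)=C1
F3 | step 10 | 1,1-dibromo derivative of 17 (dibromomethylene bridge across C2 and C3 of 15, anti to allyl) | C=CC[C@]12C=C(OC)C(=O)C=C1O[C@@]3(c4cc(OC)c(OC)c(OC)c4)C(Br)(Br)[C@@H]23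
F4 | step 9 | (3aS)-3a-allyl-3-iodo-5-methoxy-2-(3,4,5-trimethoxyphenyl)-1-benzofuran-6(3aH)-one | C=CC[C@]12C=C(OC)C(=O)C=C1OC(c1cc(OC)c(OC)c(OC)c1)=C2I
F5 | step 7 | (4R)-4-allyl-4-ethynyl-2,5-dimethoxycyclohexa-2,5-dien-1-one | C=CC[C@@]1(C#C)C(OC)=CC(=O)C(OC)=C1
F6 | step 2 | [(2S)-2-(methoxymethyl)pyrrolidin-1-yl](2,5-dimethoxyphenyl)methanone | COc1ccc(OC)c(C(=O)N2CCC[C@H]2COC)c1
F7 | step 2 | [(1S)-1-allyl-2,5-dimethoxycyclohexa-2,5-dien-1-yl][(2S)-2-(methoxymethyl)pyrrolidin-1-yl]methanone | C=CC[C@@]1(C(=O)N2CCC[C@H]2COC)C(OC)=CCC(OC)=C1
A1 | alternative 1 | 6-allyl-3-isopropoxy-4-methoxycyclohexa-2,4-dien-1-one bearing the 1-(tert-butyldimethylsilyloxy)-1-(3,4,5-trimethoxyphenyl)propan-2-yl chain on C6 | C=CC[C@@]1(C=C(OC)C(OC(C)C)=CC1=O)[C@H](C)[C@@H](O[Si](C)(C)C(C)(C)C)c1cc(OC)c(OC)c(OC)c1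
A2 | alternative 1 | 3-isopropoxy-4-methoxy-4-alkenylcyclobut-2-en-1-one whose alkenyl terminus carries the allyl group and the silyloxy aryl chain (alkene geometry and ring carbinol configuration left open) | C=CCC(=CC1(OC)C(OC(C)C)=CC1=O)[C@H](C)[C@@H](O[Si](C)(C)C(C)(C)C)c1cc(OC)c(OC)c(OC)c1
A3 | alternative 2 | cis-fused 7-methoxy-7,7a-dihydro form of 19 (C7 of either configuration) | C=CC[C@]12C=C(OC)C(=O)C(OC)[C@H]1O[C@@H](c1cc(OC)c(OC)c(OC)c1)[C@H]2C
A4 | alternative 2 | 4-allyl-4-[1-hydroxy-1-(3,4,5-trimethoxyphenyl)propan-2-yl]-2,6-dimethoxycyclohexa-2,5-dien-1-one | C=CCC1([C@H](C)[C@@H](O)c2cc(OC)c(OC)c(OC)c2)C=C(OC)C(=O)C(OC)=C1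
A5 | alternative 3 | ring A acyloin (C5 ketone, C6 carbinol of either configuration) | C=CC[C@]12CC(=O)C(O)C=C1O[C@@H](c1cc(OC)c(OC)c(OC)c1)[C@H]2C
A6 | alternative 3 | 2-aryl-3-methyl-4-allyl-4-(2-oxoethyl)-5-(2-oxoethylidene)tetrahydrofuran (alkene geometry left open) | C=CC[C@]1(CC=O)C(=CC=O)O[C@@H](c2cc(OC)c(OC)c(OC)c2)[C@H]1C
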